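The route rests on cutting the terminal 2,2-disubstituted oxirane back to an aryl ketone. The ring CH2 carbon, bonded only to the quaternary benzylic carbon and the ring oxygen, is delivered as one methylene from a sulfur ylide to the C=O of an aryl acetoxymethyl ketone. In one operation this asymmetric Corey–Chaykovsky step forms the C(quaternary)–CH2 and CH2–O bonds, closes the three-membered ring and sets the quaternary (R) stereocentre under basic conditions. Its precursor is 4-(acetoxyacetyl)-3-(triisopropylsilyloxy)benzyl (R)-2-methylbutanoate, carrying both aliphatic esters and a TIPS-masked phenol. The acid- and isomerisation-prone angelate is attached last.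

Key step: step 6

Assumption: the sense of induction is taken to follow that of aryl methyl ketones with CH2OAc in the place of methyl, which calls for the (R)-binaphthoxide complex; this is untested for the substrate class, and the antipodal complex is the immediate correction if the opposite face is attacked.

Step 1
Reactants: 1 methyl 3-hydroxy-4-iodobenzoate
Product: 2 methyl 4-iodo-3-(triisopropylsilyloxy)benzoate
Conditions: TIPSCl, imidazole, DMF, rt
Reagents that add atoms: triisopropylsilyl chloride, CC(C)[Si](Cl)(C(C)C)C(C)C
Why: Silyl ether formation masks the acidic phenol before hydride and organomagnesium chemistry, and the bulky TIPS group is chosen because it resists oxygen-to-carbon silyl shift at the later ortho-metallated stage and cleavage by acetate or ylide.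

Step 2
Reactants: 2 methyl 4-iodo-3-(triisopropylsilyloxy)benzoate
Product: 3 [4-iodo-3-(triisopropylsilyloxy)phenyl]methanol
Conditions: iBu2AlH (2.5 equiv), CH2Cl2, −78 → 0 °C; aq. KNaC4H4O6
Reagents that add atoms: none
Why: Hydride reduction of the methyl ester to the benzylic alcohol with iBu2AlH should leave the aryl iodide and the aryl silyl ether untouched at low temperature.

Step 3
Reactants: 3 [4-iodo-3-(triisopropylsilyloxy)phenyl]methanol; 4 (R)-2-methylbutanoic acid
Product: 5 4-iodo-3-(triisopropylsilyloxy)benzyl (R)-2-methylbutanoate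
Conditions: DCC, DMAP (cat.), CH2Cl2, 0 °C → rt
Reagents that add atoms: none
Why: Steglich esterification acylates the primary benzylic alcohol under near-neutral conditions, which should leave the α-stereocentre of the simple α-branched acid intact.

Step 4
Reactants: 5 4-iodo-3-(triisopropylsilyloxy)benzyl (R)-2-methylbutanoate; 6 2-chloro-N-methoxy-N-methylacetamide
Product: 9 4-(chloroacetyl)-3-(triisopropylsilyloxy)benzyl (R)-2-methylbutanoate, via arylmagnesium chloride 7 (not isolated), via magnesium-chelated hemiaminal 8 (not isolated)
Conditions: iPrMgCl·LiCl (1.1 equiv), THF, −20 °C; then 6 (1.5 equiv), −20 → 0 °C; cold 1 M HCl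
Reagents that add atoms: none
Why: Iodine–magnesium exchange at −20 °C should outpace Grignard attack on the hindered α-branched ester, and acylation by the N-methoxy-N-methyl amide (Weinreb ketone synthesis) stops at chelate 8, which releases the α-chloro ketone only on acidic quench; magnesium in place of lithium together with the TIPS group suppresses a retro-Brook shift.

Step 5
Reactants: 9 4-(chloroacetyl)-3-(triisopropylsilyloxy)benzyl (R)-2-methylbutanoate
Product: 10 4-(acetoxyacetyl)-3-(triisopropylsilyloxy)benzyl (R)-2-methylbutanoate
Conditions: CsOAc (1.5 equiv), DMF, rt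
Reagents that add atoms: caesium acetate, CC(=O)[O-].[Cs+]
Why: SN2 displacement of the activated primary α-keto chloride by acetate runs at room temperature, and the weakly basic acetate should spare the TIPS ether and the α-stereocentre of the butanoate.

Step 6
Reactants: 10 4-(acetoxyacetyl)-3-(triisopropylsilyloxy)benzyl (R)-2-methylbutanoate; 11 trimethylsulfoxonium iodide
Product: 14 4-[(R)-2-(acetoxymethyl)oxiran-2-yl]-3-(triisopropylsilyloxy)benzyl (R)-2-methylbutanoate, via dimethylsulfoxonium methylide 12 (not isolated), via sulfoxonium betaine 13 (not isolated)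
Conditions: 11, NaH, THF, reflux, filtration (solution of 12); then 10, LaLi3[(R)-binaphthoxide]3 (10 mol %), tris(2,4,6-trimethoxyphenyl)phosphine oxide (10 mol %), 5 Å molecular sieves, THF, 0 °C → rt, slow addition of 12; Et3N-buffered SiO2
Reagents that add atoms: none
Why: Proposed new method: the closest known reaction is the LaLi3(binaphthoxide)3/triarylphosphine oxide-catalysed asymmetric Corey–Chaykovsky epoxidation of aryl and alkyl methyl ketones, extended here to an α-acetoxy aryl ketone, a substrate class on which it has not been shown. Trivalent lanthanum binds and activates the ketone oxygen of 10, the only carbonyl electrophilic enough for the stabilised ylide, while a lithium binaphthoxide arm positions ylide 12, whose carbon adds to C=O to give betaine 13 (new C(quaternary)–CH2 bond). The alkoxide of 13 then displaces dimethyl sulfoxide at the CH2–S carbon in a 3-exo-tet closure (new CH2–O bond), so the former carbonyl oxygen becomes the oxirane oxygen. The quaternary stereocentre is set under catalyst control: the chiral binaphthoxide pocket has to deliver CH2 to the Re face of the ketone (O, CH2OAc, aryl clockwise), which gives the (R)-oxirane. The face selectivity required rests on the size contrast between the aryl group, twisted out of the carbonyl plane by its ortho-OTIPS substituent, and the slimmer CH2OAc arm, and the chemoselectivity required (addition in preference to enolisation of the ArCOCH2OAc unit or attack at the esters) rests on Lewis-acid activation of the ketone, the low basicity of the sulfoxonium ylide and its slow addition. The bulk of the TIPS group should also keep silyl transfer from the phenol oxygen to the betaine alkoxide slower than ring closure.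

Step 7
Reactants: 15 angelic acid [(Z)-2-methylbut-2-enoic acid], two molecules per molecule of product
Product: 16 angelic anhydride [(Z)-2-methylbut-2-enoic anhydride]
Conditions: DCC (0.5 equiv per 15), CH2Cl2, 0 °C; filtration of the urea
Reagents that add atoms: angelic acid (the second molecule of 15), C/C=C(/C)C(=O)O
Why: Carbodiimide-mediated dehydration joins two molecules of the acid through an O-acylisourea to give the symmetrical anhydride at 0 °C without chloride, heat or a nucleophilic catalyst, the agents that usually isomerise the Z-enoate to the tiglate.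

Step 8
Reactants: 14 4-[(R)-2-(acetoxymethyl)oxiran-2-yl]-3-(triisopropylsilyloxy)benzyl (R)-2-methylbutanoate; 16 angelic anhydride
Product: 18 4-[(R)-2-(acetoxymethyl)oxiran-2-yl]-3-[(Z)-2-methylbut-2-enoyloxy]benzyl (R)-2-methylbutanoate (CNP0256757.1), via tetrabutylammonium phenoxide 17 (not isolated)
Conditions: 16 (2 equiv), Bu4NF (1.1 equiv, added dropwise), THF, −40 → 0 °C; pH 7 buffer; Et3N-buffered SiO2
Reagents that add atoms: none
Why: Fluoride cleaves the aryl O–Si bond and phenoxide 17 is acylated at once by anhydride 16 (one-pot desilylation–acylation of an aryl silyl ether, nucleophilic acyl substitution), so the phenoxide has little time to attack the acetate or the oxirane, no acid is present, and the low temperature should preserve the Z geometry.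

Compound list
1 | methyl 3-hydroxy-4-iodobenzoate | COC(=O)c1ccc(I)c(O)c1 | starting material
2 | methyl 4-iodo-3-(triisopropylsilyloxy)benzoate | COC(=O)c1ccc(I)c(O[Si](C(C)C)(C(C)C)C(C)C)c1 | intermediate
3 | [4-iodo-3-(triisopropylsilyloxy)phenyl]methanol | OCc1ccc(I)c(O[Si](C(C)C)(C(C)C)C(C)C)c1 | intermediate
4 | (R)-2-methylbutanoic acid | CC[C@@H](C)C(=O)O | starting material
5 | 4-iodo-3-(triisopropylsilyloxy)benzyl (R)-2-methylbutanoate | CC(C)[Si](C(C)C)(C(C)C)Oc1cc(COC(=O)[C@H](C)CC)ccc1I | intermediate
6 | 2-chloro-N-methoxy-N-methylacetamide | CON(C)C(=O)CCl | starting material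
7 | [4-{[(R)-2-methylbutanoyloxy]methyl}-2-(triisopropylsilyloxy)phenyl]magnesium chloride (LiCl complex) | CC(C)[Si](C(C)C)(C(C)C)Oc1cc(COC(=O)[C@H](C)CC)ccc1[Mg]Cl | intermediate
8 | chloromagnesium alkoxide of the tetrahedral adduct of 7 and 6 (N,O-chelated hemiaminal; new carbon unassigned) | CC(C)[Si](C(C)C)(C(C)C)Oc1cc(COC(=O)[C@H](C)CC)ccc1C(CCl)(O[Mg]Cl)N(C)OC | intermediate
9 | 4-(chloroacetyl)-3-(triisopropylsilyloxy)benzyl (R)-2-methylbutanoate | CC(C)[Si](C(C)C)(C(C)C)Oc1cc(COC(=O)[C@H](C)CC)ccc1C(=O)CCl | intermediate
10 | 4-(acetoxyacetyl)-3-(triisopropylsilyloxy)benzyl (R)-2-methylbutanoate | CC(C)[Si](C(C)C)(C(C)C)Oc1cc(COC(=O)[C@H](C)CC)ccc1C(=O)COC(C)=O | intermediate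
11 | trimethylsulfoxonium iodide | C[S+](C)(C)=O.[I-] | starting material
12 | dimethylsulfoxonium methylide | C[S+](C)(=O)[CH2-] | intermediate
13 | catalyst-bound betaine, 1-acetoxy-2-aryl-3-(dimethylsulfoxonio)propan-2-olate with the spatial arrangement of 14 (formally S, because CH2S outranks CH2OAc) | CC(C)[Si](C(C)C)(C(C)C)Oc1cc(COC(=O)[C@H](C)CC)ccc1[C@]([O-])(COC(C)=O)C[S+](C)(C)=O | intermediate
14 | 4-[(R)-2-(acetoxymethyl)oxiran-2-yl]-3-(triisopropylsilyloxy)benzyl (R)-2-methylbutanoate | CC(C)[Si](C(C)C)(C(C)C)Oc1cc(COC(=O)[C@H](C)CC)ccc1[C@]1(COC(C)=O)CO1 | intermediate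
15 | angelic acid, (Z)-2-methylbut-2-enoic acid | C/C=C(/C)C(=O)O | starting material
16 | angelic anhydride, (Z,Z)-2-methylbut-2-enoic anhydride | C/C=C(/C)C(=O)OC(=O)/C(C)=C\C | intermediate
17 | tetrabutylammonium 2-[(R)-2-(acetoxymethyl)oxiran-2-yl]-5-{[(R)-2-methylbutanoyloxy]methyl}phenoxide | CCCC[N+](CCCC)(CCCC)CCCC.[O-]c1cc(COC(=O)[C@H](C)CC)ccc1[C@]1(COC(C)=O)CO1 | intermediate
18 | 4-[(R)-2-(acetoxymethyl)oxiran-2-yl]-3-[(Z)-2-methylbut-2-enoyloxy]benzyl (R)-2-methylbutanoate | C/C=C(/C)C(=O)Oc1cc(COC(=O)[C@H](C)CC)ccc1[C@]1(COC(C)=O)CO1 | target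

Total step count: 8 (seven in the main line plus the preparation of anhydride 16).
Longest linear sequence: 7 steps (steps 1–6 and 8, from 1).

Steps most likely to fail

1. Step 6 (Proposed new method). What may go wrong: insufficient facial discrimination at the ketone, proton transfer from the ArCOCH2OAc unit to the ylide in place of addition, or acetyl or silyl transfer to the betaine alkoxide before ring closure. The fallback uses known chemistry, sets out from 5 and comes back at 14, bypassing 9 and 10. Stille coupling of 5 with 2-(tributylstannyl)prop-2-en-1-ol (Pd(PPh3)4, CuI, DMF, 60 °C) should give 4-(3-hydroxyprop-1-en-2-yl)-3-(triisopropylsilyloxy)benzyl (R)-2-methylbutanoate F1. Sharpless asymmetric epoxidation of this 2-aryl allylic alcohol (Ti(OiPr)4, L-(+)-diethyl tartrate, tBuOOH, 4 Å molecular sieves, CH2Cl2, −20 °C) should give 4-[(S)-2-(hydroxymethyl)oxiran-2-yl]-3-(triisopropylsilyloxy)benzyl (R)-2-methylbutanoate F2, with reagent control of the oxirane configuration. Acetylation (Ac2O, Et3N, cat. DMAP, CH2Cl2, 0 °C) then arrives at 14; the descriptor changes from S to R only because CH2OAc outranks the ring CH2.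

2. Step 8. What may go wrong: Z-to-E isomerisation of the angeloyl unit by reversible conjugate addition of fluoride or carboxylate during acyl transfer, or acetyl migration and oxirane opening if the phenoxide outlives the acylating agent. The fallback sets out from 14 and comes back at 18; the five-carbon acyl group is attached without its double bond and the Z-alkene is built afterwards. Desilylation of 14 with Bu4NF in the presence of 2-[bis(2,2,2-trifluoroethoxy)phosphoryl]propanoyl chloride (THF, −40 °C) should give 2-[(R)-2-(acetoxymethyl)oxiran-2-yl]-5-{[(R)-2-methylbutanoyloxy]methyl}phenyl 2-[bis(2,2,2-trifluoroethoxy)phosphoryl]propanoate F3 (both epimers at the phosphonate carbon). Still–Gennari olefination with acetaldehyde (KN(SiMe3)2, 18-crown-6, THF, −78 °C) should then form the Z-trisubstituted enoate 18 under kinetic control.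

3. Step 4. What may go wrong: addition of the isopropyl or aryl Grignard reagent to the benzylic ester, sluggish iodine–magnesium exchange on the electron-rich ring, or deprotonation of the α-chloro amide by the hindered arylmagnesium. The fallback sets out from 5 and comes back at 10, replacing organomagnesium chemistry by a palladium-catalysed acyl-anion equivalent. Stille coupling of 5 with tributyl(1-ethoxyvinyl)stannane (PdCl2(PPh3)2, toluene, 90 °C) should give 4-(1-ethoxyvinyl)-3-(triisopropylsilyloxy)benzyl (R)-2-methylbutanoate F4. N-Bromosuccinimide in THF/H2O at 0 °C should convert the enol ether into 4-(bromoacetyl)-3-(triisopropylsilyloxy)benzyl (R)-2-methylbutanoate F5. CsOAc in DMF at rt then gives 10, the bromide taking the place of chloride 9.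

Further compounds
F1 | step 6 | 4-(3-hydroxyprop-1-en-2-yl)-3-(triisopropylsilyloxy)benzyl (R)-2-methylbutanoate | CC(C)[Si](C(C)C)(C(C)C)Oc1cc(COC(=O)[C@H](C)CC)ccc1C(=C)CO
F2 | step 6 | 4-[(S)-2-(hydroxymethyl)oxiran-2-yl]-3-(triisopropylsilyloxy)benzyl (R)-2-methylbutanoate | CC(C)[Si](C(C)C)(C(C)C)Oc1cc(COC(=O)[C@H](C)CC)ccc1[C@]1(CO)CO1
F3 | step 8 | 2-[(R)-2-(acetoxymethyl)oxiran-2-yl]-5-{[(R)-2-methylbutanoyloxy]methyl}phenyl 2-[bis(2,2,2-trifluoroethoxy)phosphoryl]propanoate | CC(C(=O)Oc1cc(COC(=O)[C@H](C)CC)ccc1[C@]1(COC(C)=O)CO1)P(=O)(OCC(F)(F)F)OCC(F)(F)F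
F4 | step 4 | 4-(1-ethoxyvinyl)-3-(triisopropylsilyloxy)benzyl (R)-2-methylbutanoate | CC(C)[Si](C(C)C)(C(C)C)Oc1cc(COC(=O)[C@H](C)CC)ccc1C(=C)OCC
F5 | step 4 | 4-(bromoacetyl)-3-(triisopropylsilyloxy)benzyl (R)-2-methylbutanoate | CC(C)[Si](C(C)C)(C(C)C)Oc1cc(COC(=O)[C@H](C)CC)ccc1C(=O)CBr
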